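How much target does the flask hold at 2.0 min, and which change raises it most? I start from the two earlier runs and from the smaller charge in the catalyst's balance, the impurity.

| setting | west | south-west | flask |
|---|---|---|---|
| substrate | 0.22 M | 0.33 M | 0.44 M |
| gas phase | 120 mM (held) | 120 mM (held) | 120 mM (held) |
| free catalyst | 44 mM | 44 mM | 44 mM |
| impurity | 21 mM | 21 mM | 21 mM |
| remark | run made earlier | run made earlier |  |
| time |  |  | 2.0 min |

| run | time / s | target / % |
|---|---|---|
| west | 20.0 | 4.6 |
| west | 40.0 | 9.1 |
| west | 60.0 | 12.9 |
| west | 80.0 | 18.1 |
| west | 90.0 | 20.0 |
| west | 120 | 25.3 |
| south-west | 20.0 | 4.8 |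
| south-west | 40.0 | 9.2 |
| south-west | 60.0 | 13.3 |
| south-west | 80.0 | 17.6 |
| south-west | 90.0 | 19.1 |
| south-west | 120 | 25.4 |

(each reading ± 0.3 percentage points)

- how much target there is at 2.0 min, in percent of the substrate charged
- concentration of dissolved gas in solution at 12 s, in percent of saturation
- the change that raises the amount of target at 2.0 min, in percent of the substrate charged most ("none" if none brings more than 2 percentage points) (amber / blue / grey / none)
- amount of target at 2.0 min, in percent of the substrate charged, after blue

- amber: doubling the amount of free catalyst, all else as stated
- blue: doubling the transfer coefficient of the gas phase, all else as stated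
- grey: doubling the saturation concentration of gas phase, all else as stated

- at the start none of the gas phase is in solution

At 120 s the west run reads 25.3% and the south-west run 25.4%, although the south-west run holds more substrate. So I treat the target as forming pseudo-first-order in substrate: [substrate] falls as exp(−kt), whatever its charge. The west reading then gives k = 0.146 min⁻¹, and the flask should reach 25.3% at 2.0 min.

West, south-west and the flask carry the same catalyst and impurity, so these runs cannot test my next step, which is an assumption. Suppose each impurity removes one catalyst for good, making the impurity the limiting reagent of that step. The balance then gives the working catalyst, the free catalyst charged minus the impurity charged 23.0 mM, and I let k follow it. Amber raises it by a factor of 2.91, which gives 57.2% target. If the rate follows dissolved gas in proportion, grey multiplies it by 2, less than amber's factor.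

The weak link is k, taken from one reading with its scatter of 0.3 percentage points. The mean of both runs at 120 s gives 0.146 min⁻¹, so I commit to 25.4% and to amber. I have no reckoning of my own for dissolved gas or for blue.

The forecast says 25%, 98% of saturation at 12 s, amber and 25.4% after blue: “Amber likely at least doubles the rate, and more if the impurity ties up catalyst”.

The simulation gives 25.3%, 92.6%, amber with a gain of 31 points, and 26.2% after blue.

    2 dissolved gas → homo dimer (k = 0.180 L mol⁻¹ s⁻¹)
    gas phase ⇌ dissolved gas, rate k2*(csat - [dissolved gas]) (kL = 0.620 s⁻¹)
    substrate + dissolved gas + free catalyst → free catalyst + target (k = 0.960 L² mol⁻² s⁻¹)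
    free catalyst + impurity → spent catalyst (k = 180 L mol⁻¹ s⁻¹)

In the flask the working catalyst is 52.3% of the charge, and the simulated flask holds 52.3% free catalyst with 0% impurity left at 2.00 min. The neighbouring flask is charged with 0.0084 M of impurity instead. Its working catalyst is 35.6 mM, which multiplies k by 1.55 and gives 36.4% target. The simulated neighbouring flask holds 80.9% free catalyst and 36.1% target at 2.00 min.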